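**Plan**
- Retrosynthesis: the C-4 carbinol goes back to a ketone. Ring A is then cut at O-1–C-6 and C-2–C-3 (retro-hetero-Diels–Alder) into 4-(pivaloyloxy)benzaldehyde and an acyclic 2-silyloxy-1,3-diene that holds the whole second diarylheptanoid. The diene's parent enone is cut at its C=C (aldol condensation), at the styryl–C bond (1,4-addition) and at the carbinol–allyl bond (allylation).
- Forward: the chain is built first (allylation, cross-metathesis, 1,4-addition, aldol condensation, silyl dienol ether). Ring A then arises in one cycloaddition, followed by C-3 epimerization, ketone reduction and global deprotection.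
- Enabling feature: in the tetrahydropyran, O-1–C-2(aryl) is a latent aryl aldehyde C=O and C-3–C-4(O)–C-5–C-6 is a latent 2-oxydiene, so the 4-oxygenated ring is a hetero-Diels–Alder retron. The helpers are the triethylsilyl enol ether and ketone oxidation level at C-4 and the electron-withdrawing pivalate on the aldehyde; all are removed later.
- Stereochemistry: the side-chain carbinol comes from the (R)-BINOL/Ti(OiPr)4 allylation and the styryl-bearing centre from Rh/(S)-BINAP. C-2 and C-6 come from the chromium catalyst and the endo rule, C-3 from thermodynamic epimerization, and C-4 from equatorial hydride delivery.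

Key step: step 13

Assumption: the facial senses of the three chiral catalysts (steps 3, 8 and 13) are taken to be those recalled for simple aliphatic aldehydes, acyclic (E)-enones and simple aldehydes; if one proves opposite on these substrates, the antipodal ligand is used.

Abbreviations: TIPS = triisopropylsilyl, TBS = tert-butyldimethylsilyl, TES = triethylsilyl, Piv = pivaloyl, Bpin = pinacolboryl.

**Step 1**
Reactants: 1 methyl 3-(4-hydroxyphenyl)propanoate
Product: 2 methyl 3-[4-(triisopropylsilyloxy)phenyl]propanoate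
Conditions: TIPSCl, imidazole, DMF, rt
Reagents that add atoms: triisopropylsilyl chloride, CC(C)[Si](Cl)(C(C)C)C(C)C
Why: Imidazole-promoted silylation of the phenol gives a silyl ether that is robust to the basic and organometallic steps that follow.

**Step 2**
Reactants: 2 methyl 3-[4-(triisopropylsilyloxy)phenyl]propanoate
Product: 3 3-[4-(triisopropylsilyloxy)phenyl]propanal
Conditions: iBu2AlH (1.05 equiv), CH2Cl2, −78 °C; aqueous work-up
Reagents that add atoms: none
Why: Partial reduction of the ester stops at the aldehyde because the tetrahedral aluminium hemiacetal is stable at −78 °C.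

**Step 3**
Reactants: 3 3-[4-(triisopropylsilyloxy)phenyl]propanal
Product: 4 (S)-1-[4-(triisopropylsilyloxy)phenyl]hex-5-en-3-ol
Conditions: allyltributylstannane, (R)-BINOL (10 mol%), Ti(OiPr)4 (10 mol%), 4 Å MS, CH2Cl2, −20 °C; aq NaHCO3
Reagents that add atoms: allyltributylstannane, C=CC[Sn](CCCC)(CCCC)CCCC
Why: In the Keck asymmetric allylation the BINOL–titanium Lewis acid should direct allyl transfer to the Re face of the aldehyde and so set the (S)-carbinol of the side chain.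

**Step 4**
Reactants: 4 (S)-1-[4-(triisopropylsilyloxy)phenyl]hex-5-en-3-ol
Product: 5 (S)-3-(tert-butyldimethylsilyloxy)-1-[4-(triisopropylsilyloxy)phenyl]hex-5-ene
Conditions: TBSCl, imidazole, DMF, rt
Reagents that add atoms: tert-butyldimethylsilyl chloride, CC(C)(C)[Si](C)(C)Cl
Why: Silyl ether formation masks the carbinol so that it cannot form a hemiketal with the later ketone or undergo elimination.

**Step 5**
Reactants: 5 (S)-3-(tert-butyldimethylsilyloxy)-1-[4-(triisopropylsilyloxy)phenyl]hex-5-ene; 6 but-3-en-2-one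
Product: 7 (S,E)-6-(tert-butyldimethylsilyloxy)-8-[4-(triisopropylsilyloxy)phenyl]oct-3-en-2-one
Conditions: 6 (3 equiv), second-generation Hoveyda–Grubbs catalyst (5 mol%), CH2Cl2, 40 °C
Reagents that add atoms: none
Why: Olefin cross-metathesis of a terminal alkene with an electron-poor vinyl ketone should give the (E)-enone selectively and leave the stereocentre untouched.

**Step 6**
Reactants: 8 4-hydroxybenzaldehyde
Product: 9 4-(triisopropylsilyloxy)benzaldehyde
Conditions: TIPSCl, imidazole, DMF, rt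
Reagents that add atoms: triisopropylsilyl chloride, CC(C)[Si](Cl)(C(C)C)C(C)C
Why: Silylation of the phenol as in step 1.

**Step 7**
Reactants: 9 4-(triisopropylsilyloxy)benzaldehyde
Product: 10 (E)-2-{2-[4-(triisopropylsilyloxy)phenyl]ethenyl}-4,4,5,5-tetramethyl-1,3,2-dioxaborolane
Conditions: CH2(Bpin)2, LiTMP, THF, 0 °C; then 9, −78 °C → rt
Reagents that add atoms: bis(pinacolato)borylmethane, CC1(C)OB(CB2OC(C)(C)C(C)(C)O2)OC1(C)C
Why: In the boron-Wittig olefination the lithiated gem-diboronate adds to the aldehyde and syn B–O elimination should give the (E)-alkenyl boronate.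

**Step 8**
Reactants: 7 (S,E)-6-(tert-butyldimethylsilyloxy)-8-[4-(triisopropylsilyloxy)phenyl]oct-3-en-2-one; 10 (E)-alkenyl pinacol boronate
Product: 11 (4R,6S)-6-(tert-butyldimethylsilyloxy)-8-[4-(triisopropylsilyloxy)phenyl]-4-{(E)-2-[4-(triisopropylsilyloxy)phenyl]ethenyl}octan-2-one
Conditions: Rh(acac)(C2H4)2 (3 mol%), (S)-BINAP (3.3 mol%), K3PO4 (0.5 equiv), dioxane/H2O (10:1), 50 °C
Reagents that add atoms: none
Why: In the Hayashi–Miyaura 1,4-addition the alkenylrhodium–(S)-BINAP species should add to the Re face of the β-carbon of the (E)-enone, setting the (4R) centre under catalyst control since the existing (6S) centre is remote.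

**Step 9**
Reactants: 11 (4R,6S)-methyl ketone; 3 3-[4-(triisopropylsilyloxy)phenyl]propanal
Product: 12 (7R,9S)-3-hydroxy-9-(tert-butyldimethylsilyloxy)-1,11-bis[4-(triisopropylsilyloxy)phenyl]-7-{(E)-2-[4-(triisopropylsilyloxy)phenyl]ethenyl}undecan-5-one (both C-3 epimers)
Conditions: LiN(iPr)2, THF, −78 °C; then 3; water quench
Reagents that add atoms: none
Why: Kinetic deprotonation occurs at the methyl group, and aldol addition of that lithium enolate to the aldehyde gives a carbinol whose configuration is erased in the next step.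

**Step 10**
Reactants: 12 β-hydroxy ketone
Product: 14 (3E,7R,9S)-9-(tert-butyldimethylsilyloxy)-1,11-bis[4-(triisopropylsilyloxy)phenyl]-7-{(E)-2-[4-(triisopropylsilyloxy)phenyl]ethenyl}undec-3-en-5-one, via β-mesyloxy ketone 13 (not isolated)
Conditions: MsCl, Et3N, CH2Cl2, 0 °C; then DBU, rt
Reagents that add atoms: none
Why: Mesylation followed by E1cB elimination should give the conjugated (E)-enone.

**Step 11**
Reactants: 14 (3E,7R,9S)-enone
Product: 15 (3E,5Z,7S,9S)-9-(tert-butyldimethylsilyloxy)-5-(triethylsilyloxy)-1,11-bis[4-(triisopropylsilyloxy)phenyl]-7-{(E)-2-[4-(triisopropylsilyloxy)phenyl]ethenyl}undeca-3,5-diene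
Conditions: Et3SiOTf, Et3N, Et2O, 0 °C
Reagents that add atoms: triethylsilyl triflate, CC[Si](CC)(CC)OS(=O)(=O)C(F)(F)F
Why: Soft enolization with silyl triflate and amine takes place at the α′-CH2 and should give the cross-conjugated (Z)-silyl enol ether, the geometry that keeps allylic strain lowest and that the cycloaddition needs.

**Step 12**
Reactants: 8 4-hydroxybenzaldehyde
Product: 16 4-formylphenyl pivalate
Conditions: PivCl, Et3N, DMAP (cat.), CH2Cl2, 0 °C → rt
Reagents that add atoms: pivaloyl chloride, CC(C)(C)C(=O)Cl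
Why: O-acylation gives a phenol ester that, unlike a silyl ether, makes the aldehyde more electrophilic for the cycloaddition.

**Step 13**
Reactants: 15 (3E,5Z,7S,9S)-2-silyloxydiene; 16 4-formylphenyl pivalate
Product: 17 4-[(2S,3S,6S)-3-{(1E,3S,5S)-5-(tert-butyldimethylsilyloxy)-1,7-bis[4-(triisopropylsilyloxy)phenyl]hept-1-en-3-yl}-4-(triethylsilyloxy)-6-{2-[4-(triisopropylsilyloxy)phenyl]ethyl}-3,6-dihydro-2H-pyran-2-yl]phenyl pivalate (2,3,6-all-cis)
Conditions: [CrCl(L)] (10 mol%; L = dianion of the Schiff base of (1S,2R)-1-aminoindan-2-ol and 3-(1-adamantyl)-2-hydroxy-5-methylbenzaldehyde; trivalent chromium), powdered 4 Å MS, minimal TBME, rt, 48–72 h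
Reagents that add atoms: none
Why: The chromium Lewis acid binds the aldehyde of 16 and the diene of 15 adds across the C=O in a concerted, asynchronous hetero-Diels–Alder reaction, in which the silyl enol ether terminus (future ring C-3) bonds to the carbonyl carbon and the carbonyl oxygen bonds to the diene terminus that carries the arylethyl group (future C-6); the closest known reaction type is the chromium Schiff-base-catalysed hetero-Diels–Alder reaction of 1,4-disubstituted 2-silyloxydienes with aldehydes. Ring A, the six-membered dihydropyran, is closed by [4+2] cycloaddition, both bonds forming suprafacially on one face of the s-cis diene through an endo transition state. C-2 should be set by the catalyst, which exposes the Si face of the aldehyde, while C-6 and C-3 follow from the endo rule and the (E,Z) diene geometry, which together give the 2,3,6-all-cis array (C-3 is inverted in step 14). The step needs regioselectivity, which the 2-silyloxy group secures by making the future C-3 the nucleophilic terminus, and chemoselectivity, which the pairing of an electron-rich diene with an electron-poor pivaloyloxy aldehyde secures, since no other π-system of 15 is a partner for the aldehyde. It also needs catalyst control over the diene face, which is plausible because the allylic stereocentre carries two arms (CH2 and CH=) of similar size at the point of attachment.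

**Step 14**
Reactants: 17 all-cis cycloadduct
Product: 19 4-[(2S,3R,6S)-3-{(1E,3S,5S)-5-(tert-butyldimethylsilyloxy)-1,7-bis[4-(triisopropylsilyloxy)phenyl]hept-1-en-3-yl}-4-oxo-6-{2-[4-(triisopropylsilyloxy)phenyl]ethyl}tetrahydro-2H-pyran-2-yl]phenyl pivalate (2,3-trans-2,6-cis), via all-cis (2S,3S,6S)-ketone 18 (not isolated)
Conditions: 1 M HCl, THF, 0 °C; then DBU (0.5 equiv), CH2Cl2, rt
Reagents that add atoms: none
Why: Acid hydrolysis of the silyl enol ether (protonation at C-5) should give the 2,3-cis ketone, and DBU should then epimerize C-3 through the enolate to the all-equatorial 2,3-trans-2,6-cis ketone under thermodynamic control.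

**Step 15**
Reactants: 19 (2S,3R,6S)-ketone
Product: 20 4-[(2S,3S,4S,6S)-3-{(1E,3S,5S)-5-(tert-butyldimethylsilyloxy)-1,7-bis[4-(triisopropylsilyloxy)phenyl]hept-1-en-3-yl}-4-hydroxy-6-{2-[4-(triisopropylsilyloxy)phenyl]ethyl}tetrahydro-2H-pyran-2-yl]phenyl pivalate
Conditions: LiBH(sBu)3, THF, −78 °C; water quench
Reagents that add atoms: none
Why: The bulky trialkylborohydride should attack the chair ketone along the equatorial trajectory and give the axial (4S) alcohol, cis to the C-3 substituent.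

**Step 16**
Reactants: 20 (2S,3S,4S,6S)-alcohol
Product: 22 blepharocalyxin C, via pentahydroxy monopivalate 21 (not isolated)
Conditions: Bu4NF, AcOH, THF, 0 °C → rt; then K2CO3, MeOH, rt
Reagents that add atoms: none
Why: Buffered fluoride should cleave the three aryl silyl ethers and the secondary alkyl silyl ether, and base-catalysed methanolysis then removes the aryl pivalate without touching any stereocentre.

**Compound list**
1 | methyl 3-(4-hydroxyphenyl)propanoate | COC(=O)CCc1ccc(O)cc1 | starting material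
2 | methyl 3-[4-(triisopropylsilyloxy)phenyl]propanoate | COC(=O)CCc1ccc(O[Si](C(C)C)(C(C)C)C(C)C)cc1 | intermediate
3 | 3-[4-(triisopropylsilyloxy)phenyl]propanal | O=CCCc1ccc(O[Si](C(C)C)(C(C)C)C(C)C)cc1 | intermediate
4 | (S)-1-[4-(triisopropylsilyloxy)phenyl]hex-5-en-3-ol | C=CC[C@@H](O)CCc1ccc(O[Si](C(C)C)(C(C)C)C(C)C)cc1 | intermediate
5 | (S)-3-(tert-butyldimethylsilyloxy)-1-[4-(triisopropylsilyloxy)phenyl]hex-5-ene | C=CC[C@@H](O[Si](C)(C)C(C)(C)C)CCc1ccc(O[Si](C(C)C)(C(C)C)C(C)C)cc1 | intermediate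
6 | but-3-en-2-one (methyl vinyl ketone) | C=CC(C)=O | starting material
7 | (S,E)-6-(tert-butyldimethylsilyloxy)-8-[4-(triisopropylsilyloxy)phenyl]oct-3-en-2-one | CC(=O)/C=C/C[C@@H](O[Si](C)(C)C(C)(C)C)CCc1ccc(O[Si](C(C)C)(C(C)C)C(C)C)cc1 | intermediate
8 | 4-hydroxybenzaldehyde | O=Cc1ccc(O)cc1 | starting material
9 | 4-(triisopropylsilyloxy)benzaldehyde | O=Cc1ccc(O[Si](C(C)C)(C(C)C)C(C)C)cc1 | intermediate
10 | (E)-2-{2-[4-(triisopropylsilyloxy)phenyl]ethenyl}-4,4,5,5-tetramethyl-1,3,2-dioxaborolane | CC(C)[Si](C(C)C)(C(C)C)Oc1ccc(/C=C/B2OC(C)(C)C(C)(C)O2)cc1 | intermediate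
11 | (4R,6S)-6-(tert-butyldimethylsilyloxy)-8-[4-(triisopropylsilyloxy)phenyl]-4-{(E)-2-[4-(triisopropylsilyloxy)phenyl]ethenyl}octan-2-one | CC(C)[Si](C(C)C)(C(C)C)Oc1ccc(/C=C/[C@H](C[C@@H](O[Si](C)(C)C(C)(C)C)CCc2ccc(O[Si](C(C)C)(C(C)C)C(C)C)cc2)CC(C)=O)cc1 | intermediate
12 | (7R,9S)-3-hydroxy-9-(tert-butyldimethylsilyloxy)-1,11-bis[4-(triisopropylsilyloxy)phenyl]-7-{(E)-2-[4-(triisopropylsilyloxy)phenyl]ethenyl}undecan-5-one, both C-3 epimers | CC(C)[Si](C(C)C)(C(C)C)Oc1ccc(/C=C/[C@H](C[C@@H](O[Si](C)(C)C(C)(C)C)CCc2ccc(O[Si](C(C)C)(C(C)C)C(C)C)cc2)CC(=O)CC(O)CCc2ccc(O[Si](C(C)C)(C(C)C)C(C)C)cc2)cc1 | intermediate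
13 | 3-methanesulfonate of 12 | CC(C)[Si](C(C)C)(C(C)C)Oc1ccc(/C=C/[C@H](C[C@@H](O[Si](C)(C)C(C)(C)C)CCc2ccc(O[Si](C(C)C)(C(C)C)C(C)C)cc2)CC(=O)CC(OS(C)(=O)=O)CCc2ccc(O[Si](C(C)C)(C(C)C)C(C)C)cc2)cc1 | intermediate
14 | (3E,7R,9S)-9-(tert-butyldimethylsilyloxy)-1,11-bis[4-(triisopropylsilyloxy)phenyl]-7-{(E)-2-[4-(triisopropylsilyloxy)phenyl]ethenyl}undec-3-en-5-one | CC(C)[Si](C(C)C)(C(C)C)Oc1ccc(/C=C/[C@H](C[C@@H](O[Si](C)(C)C(C)(C)C)CCc2ccc(O[Si](C(C)C)(C(C)C)C(C)C)cc2)CC(=O)/C=C/CCc2ccc(O[Si](C(C)C)(C(C)C)C(C)C)cc2)cc1 | intermediate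
15 | (3E,5Z,7S,9S)-9-(tert-butyldimethylsilyloxy)-5-(triethylsilyloxy)-1,11-bis[4-(triisopropylsilyloxy)phenyl]-7-{(E)-2-[4-(triisopropylsilyloxy)phenyl]ethenyl}undeca-3,5-diene | CC(C)[Si](C(C)C)(C(C)C)Oc1ccc(/C=C/[C@H](C[C@@H](O[Si](C)(C)C(C)(C)C)CCc2ccc(O[Si](C(C)C)(C(C)C)C(C)C)cc2)/C=C(O[Si](CC)(CC)CC)/C=C/CCc2ccc(O[Si](C(C)C)(C(C)C)C(C)C)cc2)cc1 | intermediate
16 | 4-formylphenyl pivalate | CC(C)(C)C(=O)Oc1ccc(C=O)cc1 | intermediate
17 | (2S,3S,6S)-all-cis 4-(triethylsilyloxy)-3,6-dihydro-2H-pyran cycloadduct (full name in step 13) | CC(C)[Si](C(C)C)(C(C)C)Oc1ccc(/C=C/[C@H](C[C@@H](O[Si](C)(C)C(C)(C)C)CCc2ccc(O[Si](C(C)C)(C(C)C)C(C)C)cc2)[C@H]2[C@@H](c3ccc(OC(=O)C(C)(C)C)cc3)O[C@@H](CCc3ccc(O[Si](C(C)C)(C(C)C)C(C)C)cc3)C=C2O[Si](CC)(CC)CC)cc1 | intermediate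
18 | (2S,3S,6S)-all-cis tetrahydropyran-4-one (C-3 epimer of 19) | CC(C)[Si](C(C)C)(C(C)C)Oc1ccc(/C=C/[C@H](C[C@@H](O[Si](C)(C)C(C)(C)C)CCc2ccc(O[Si](C(C)C)(C(C)C)C(C)C)cc2)[C@H]2[C@@H](c3ccc(OC(=O)C(C)(C)C)cc3)O[C@@H](CCc3ccc(O[Si](C(C)C)(C(C)C)C(C)C)cc3)CC2=O)cc1 | intermediate
19 | (2S,3R,6S)-2,3-trans-2,6-cis tetrahydropyran-4-one (full name in step 14) | CC(C)[Si](C(C)C)(C(C)C)Oc1ccc(/C=C/[C@H](C[C@@H](O[Si](C)(C)C(C)(C)C)CCc2ccc(O[Si](C(C)C)(C(C)C)C(C)C)cc2)[C@@H]2[C@@H](c3ccc(OC(=O)C(C)(C)C)cc3)O[C@@H](CCc3ccc(O[Si](C(C)C)(C(C)C)C(C)C)cc3)CC2=O)cc1 | intermediate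
20 | (2S,3S,4S,6S)-tetrahydropyran-4-ol with axial hydroxyl (full name in step 15) | CC(C)[Si](C(C)C)(C(C)C)Oc1ccc(/C=C/[C@H](C[C@@H](O[Si](C)(C)C(C)(C)C)CCc2ccc(O[Si](C(C)C)(C(C)C)C(C)C)cc2)[C@@H]2[C@@H](c3ccc(OC(=O)C(C)(C)C)cc3)O[C@@H](CCc3ccc(O[Si](C(C)C)(C(C)C)C(C)C)cc3)C[C@@H]2O)cc1 | intermediate
21 | blepharocalyxin C mono-pivalate (pivalate on the C-2 aryl group) | Oc1ccc(/C=C/[C@H](C[C@@H](O)CCc2ccc(O)cc2)[C@@H]2[C@@H](c3ccc(OC(=O)C(C)(C)C)cc3)O[C@@H](CCc3ccc(O)cc3)C[C@@H]2O)cc1 | intermediate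
22 | blepharocalyxin C | Oc1ccc(/C=C/[C@H](C[C@@H](O)CCc2ccc(O)cc2)[C@@H]2[C@@H](c3ccc(O)cc3)O[C@@H](CCc3ccc(O)cc3)C[C@@H]2O)cc1 | target

**Step count and risks**
Total steps: 16. Longest linear sequence: 13 (steps 1–5, 8–11, 13–16).

Most likely to fail:

1. Step 13. The cycloaddition may be slow at the hindered, α-branched diene terminus, and the allylic stereocentre may prefer the diene face opposite to the one the catalyst demands, so conversion or the ring-to-side-chain diastereoselectivity may be poor. Fallback, stepwise aldol then oxa-Michael: it sets out from enone 14 (with 16). Enolization at the α′-CH2 with diisopinocampheylboron triflate and iPr2NEt (the pinene antipode chosen to attack the aldehyde Si face) and syn-aldol addition to 16 give the syn-aldol adduct F1. Acid-mediated 6-endo oxa-Michael cyclization (Amberlyst-15, CH2Cl2) closes ring A to the all-cis ketone 18, where it comes back to the route; the DBU stage of step 14 takes 18 to 19.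

2. Step 8. Protodeboronation of the electron-rich styryl boronate may outrun transmetalation, the δ-silyloxy group may be lost by vinylogous elimination in the basic aqueous medium, or facial control may be insufficient. Fallback, auxiliary-controlled cuprate addition: it sets out from 5 and 9. Cross-metathesis of 5 with (S)-3-acryloyl-4-phenyloxazolidin-2-one (second-generation Hoveyda–Grubbs catalyst) gives the enoyl imide F2. Takai olefination of 9 (CrCl2, divalent chromium; CHI3) gives the (E)-iodoalkene F3. Iodine–magnesium exchange on F3 (iPrMgCl·LiCl) and CuBr·SMe2-mediated 1,4-addition to F2, anti to the phenyl group of the chelated imide, give the adduct F4. Me(MeO)NH·HCl with Me3Al gives the Weinreb amide F5, and MeMgBr brings the route back at methyl ketone 11.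

3. Step 15. Hydride delivery to the ketone flanked by the branched C-3 substituent may be slow, may lose facial selectivity, or may be accompanied by attack on the aryl pivalate. Fallback, reduction then inversion: it sets out from 19. NaBH4 (MeOH/THF, −20 °C) gives the equatorial alcohol F6. Mitsunobu inversion (4-nitrobenzoic acid, PPh3, diisopropyl azodicarboxylate) gives the axial 4-nitrobenzoate F7. The conditions of step 16 then remove the silyl groups and, in the K2CO3/MeOH stage, both esters, and the route comes back at 22.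

**Further compounds**
F1 | step 13 | 4-[(1S,2S,4E)-1-hydroxy-3-oxo-2-{(1E,3S,5S)-5-(tert-butyldimethylsilyloxy)-1,7-bis[4-(triisopropylsilyloxy)phenyl]hept-1-en-3-yl}-7-[4-(triisopropylsilyloxy)phenyl]hept-4-en-1-yl]phenyl pivalate (syn-aldol) | CC(C)[Si](C(C)C)(C(C)C)Oc1ccc(/C=C/[C@H](C[C@@H](O[Si](C)(C)C(C)(C)C)CCc2ccc(O[Si](C(C)C)(C(C)C)C(C)C)cc2)[C@H](C(=O)/C=C/CCc2ccc(O[Si](C(C)C)(C(C)C)C(C)C)cc2)[C@H](O)c2ccc(OC(=O)C(C)(C)C)cc2)cc1
F2 | step 8 | (S)-3-{(S,E)-5-(tert-butyldimethylsilyloxy)-7-[4-(triisopropylsilyloxy)phenyl]hept-2-enoyl}-4-phenyloxazolidin-2-one | O=C1OC[C@H](c2ccccc2)N1C(=O)/C=C/C[C@@H](O[Si](C)(C)C(C)(C)C)CCc1ccc(O[Si](C(C)C)(C(C)C)C(C)C)cc1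
F3 | step 8 | (E)-1-(2-iodoethenyl)-4-(triisopropylsilyloxy)benzene | CC(C)[Si](C(C)C)(C(C)C)Oc1ccc(/C=C/I)cc1
F4 | step 8 | (S)-3-[(3R,5S)-5-(tert-butyldimethylsilyloxy)-7-[4-(triisopropylsilyloxy)phenyl]-3-{(E)-2-[4-(triisopropylsilyloxy)phenyl]ethenyl}heptanoyl]-4-phenyloxazolidin-2-one | CC(C)[Si](C(C)C)(C(C)C)Oc1ccc(/C=C/[C@H](C[C@@H](O[Si](C)(C)C(C)(C)C)CCc2ccc(O[Si](C(C)C)(C(C)C)C(C)C)cc2)CC(=O)N2[C@@H](c3ccccc3)COC2=O)cc1
F5 | step 8 | (3R,5S)-5-(tert-butyldimethylsilyloxy)-N-methoxy-N-methyl-7-[4-(triisopropylsilyloxy)phenyl]-3-{(E)-2-[4-(triisopropylsilyloxy)phenyl]ethenyl}heptanamide | CC(C)[Si](C(C)C)(C(C)C)Oc1ccc(/C=C/[C@H](C[C@@H](O[Si](C)(C)C(C)(C)C)CCc2ccc(O[Si](C(C)C)(C(C)C)C(C)C)cc2)CC(=O)N(C)OC)cc1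
F6 | step 15 | (2S,3S,4R,6S)-C-4 epimer of 20 (equatorial hydroxyl) | CC(C)[Si](C(C)C)(C(C)C)Oc1ccc(/C=C/[C@H](C[C@@H](O[Si](C)(C)C(C)(C)C)CCc2ccc(O[Si](C(C)C)(C(C)C)C(C)C)cc2)[C@@H]2[C@@H](c3ccc(OC(=O)C(C)(C)C)cc3)O[C@@H](CCc3ccc(O[Si](C(C)C)(C(C)C)C(C)C)cc3)C[C@H]2O)cc1
F7 | step 15 | 4-nitrobenzoate of 20 (axial ester at C-4) | CC(C)[Si](C(C)C)(C(C)C)Oc1ccc(/C=C/[C@H](C[C@@H](O[Si](C)(C)C(C)(C)C)CCc2ccc(O[Si](C(C)C)(C(C)C)C(C)C)cc2)[C@@H]2[C@@H](c3ccc(OC(=O)C(C)(C)C)cc3)O[C@@H](CCc3ccc(O[Si](C(C)C)(C(C)C)C(C)C)cc3)C[C@@H]2OC(=O)c3ccc([N+](=O)[O-])cc3)cc1
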